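The easy step is a balance on the substrate, the limiting reagent, of which we charge less than of partner: whatever does not appear as target is still substrate or has gone somewhere else.

common to all: substrate 0.41 M
- Thursday's: partner 0.43 M; capture agent 0.084 M; run made earlier
- south: partner 0.430 M; capture agent 0.0150 M; time 50 h
- south-east: partner 0.430 M; capture agent 0.0400 M; time 50 h
- north: partner 0.430 M; capture agent 0.120 M; time 50 h

Thursday's run (percent of the substrate charged)

| time / h | target / % |
|---|---|
| 2.00 | 34.6 |
| 6.00 | 61.2 |
| 12.0 | 70.1 |
| 20.0 | 71.1 |
| 25.0 | 72.9 |

(scatter of a reading: 1 percentage point)

- the numbers in the tables scatter by 1 percentage point (one standard deviation)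
- no earlier run changes the charge of capture agent; that part of a forecast is a guess
- "hardly changes" means that all values lie within two and a half points (for a concentration: within two and a half percent of the largest)

1. amount of target at the end, in percent of the substrate charged for south, south-east, north, in this order
2. how the row runs (falls all the way / rises all the way / hardly changes / falls, then rises / rises, then falls)

Thursday's run levels off, going from 70.1% at 12.0 h to 72.9% at 25.0 h. We take that last reading as its plateau, and the asked time is twice as long, so we expect the three flasks to stand on their plateaus as well. The balance gives the share of the substrate not found as target, which we call the loss: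

lost share = 27.1% of the substrate charged

Our bench rule, which is an assumption, counts one substrate for each capture agent. This gives the capture ceiling, the share of the substrate that the charge of capture agent matches one for one:

capture ceiling = [capture agent] / [substrate], as charged = 0.084 M / 0.41 M = 20.5%

The rule can explain a loss only while lost share / ceiling stays at or below one. In Thursday's run, this ratio reads 1.32, so the loss exceeds the ceiling. As read, and on this rule, 6.6 percentage points therefore lies beyond the reach of the capture agent, about a quarter of the loss.

The ceiling runs from 3.66% in south to 29.3% in north, which leaves room for a fall. No earlier run shows how much of that room is used, so our next step is a guess: we treat the whole loss as independent of the capture agent and commit to about 72.9% in each flask, a flat row.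

The forecast differs from our flat row, giving 68.9%, 69.9% and 73.7%, and its shape is: rises all the way, in its words “The yield rises gently”.

The flasks give 73.4%, 73.2% and 72.6%, and the shape of the row is: hardly changes.

    open intermediate + capture agent → trapped intermediate (k = 0.0480 L mol⁻¹ h⁻¹)
    substrate → open intermediate (k = 1.50 h⁻¹)
    2 open intermediate → homo product (k = 0.410 L mol⁻¹ h⁻¹)
    partner + open intermediate → target (k = 1.10 L mol⁻¹ h⁻¹)

At 50.0 h, trapped intermediate stands at 0.187% of the substrate charged in south, which is 5.12% of that flask's ceiling, and at 1.47% in north, which is 5.01% of a ceiling of 29.3%. In south, open intermediate has a half-life of 40 d by the capture step alone, with the other concentrations as charged, against 1.5 h by the step with partner at 0.462 h.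

All runs are simulated for substances that don't exist, noise included.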